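## The problem

The target (15) is a stilbenolignan: a 2,3-dihydro-1,4-benzodioxine (O1, C2, C3, O4, C4a–C8a) whose benzo ring is the catechol ring of piceatannol. C2 carries CH2OH, C3 the 4-hydroxy-3,5-dimethoxyphenyl (syringyl) ring, and C6 the (E)-3,5-dihydroxystyryl group.

C2 and C3 are adjacent stereocentres, both R, trans, each bound to one ring oxygen. They differ in risk. C3 is a benzylic ether para to a free phenol, so it can open to a quinone methide and re-close to the more stable trans ring. C2 has no such correction, so its absolute configuration must be set once and never touched again.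

The two catechol oxygens must be told apart: O1 (on C2) is para to C6 and O4 (on C3) is meta. The E-stilbene with a free resorcinol rules out hydrogenolysis, oxidants and strong acid late in the route. An aldehyde handle at C6 would not survive a carbonyl reduction elsewhere.

The feature that opens the problem is the C2–C3 edge of the dioxane ring. With C3 as an aryl ketone and the CH2OH carbon as an ester, C2–H is the methine of a 1,3-dicarbonyl compound that already bears O1, so C2 epimerises freely. O4 is then simply the oxygen of the C3 carbinol. The ring can therefore be closed at the aryl bond O4–C4a, leaving both stereocentres untouched.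

## Retrosynthesis

**15 ⇒ 14.** The O–MOM bonds of three phenols and the O–Si bond of the primary alcohol are cut. All four groups should fall in one methanolic acid step, so no hydrogenolysis ever meets the stilbene.

**14 ⇒ 10 + 13.** The C6–C(vinyl) bond is cut (Mizoroki–Heck). An olefination at a C6 aldehyde is the neighbouring cut, but an aldehyde would be reduced in the key step. Carrying the stilbene from the start would expose it to seven steps. Bromide 10 and styrene 13 are simple and robust. The forward reaction must be E-selective at an electron-rich aryl bromide.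

**10 ⇒ 9.** The aryl bond O4–C4a is cut, not the benzylic bond O4–C3 that is usually chosen. The benzylic cut needs a free, differentiated catechol and an SN2 or SN1 event at C3. The aryl cut breaks no bond at C2 or C3. It also turns the catechol regiochemistry into the fixed positions of OH, I and Br on the purchased phenol 5. The forward reaction is a copper-catalysed intramolecular O-arylation at C–I in the presence of C–Br.

**9 ⇒ 8 ⇒ 7.** These are functional-group changes only. The CH2OH group is an ester in 7. The primary hydroxyl of 8 is silylated so that only the C3 carbinol can close a ring.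

**7 ⇒ 6.** This is the key disconnection: the C3–H bond, and with it the configuration of C2. Racemic, configurationally labile keto ester 6 has no stereochemical information. Asymmetric transfer hydrogenation under dynamic kinetic resolution should turn it into the single syn isomer 7. Syn in 7 becomes trans in 10 because the later closure retains both centres.

**6 ⇒ 4 + 5 ⇒ 3 ⇒ 2 ⇒ 1.** O1–C2 is cut (phenoxide SN2 on an α-chloro-β-keto ester). Then C2–Cl, then C1–C2 (Claisen condensation with diethyl carbonate), then the MOM ether, back to acetosyringone 1.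

**13 ⇒ 12 ⇒ 11.** The vinyl C=C is cut (Wittig methylenation), then the two MOM ethers, back to 3,5-dihydroxybenzaldehyde 11.

## Roads not taken

**Alternative 1:** The most obvious cut removes O1–C2 and O4–C3 together, as in the presumed biosynthesis. Piceatannol A1 and sinapyl alcohol A2 would be coupled oxidatively (Ag2O or a peroxidase). The quinone methide A3 would form by radical coupling and be trapped by the neighbouring phenol. C2 would be created in a radical–radical coupling with no chiral influence, so the product could only be racemic. Both partners also homo-couple, the choice between the two catechol oxygens is only electronically biased, and the free stilbene polyphenol meets an oxidant. The chosen plan sets C2 by a catalyst and fixes the regiochemistry in a purchased phenol.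

**Alternative 2:** The reagent-controlled linear route: asymmetric dihydroxylation of cinnamate A4 to diol A5, then two C–O substitutions at carbon. The first would be a Mitsunobu etherification at C2 with a mono-protected catechol; the second, after reduction and deprotection, a benzylic ring closure at C3. Each stereocentre of A5 must survive an inversion at carbon. The benzylic one sits on a syringyl-stabilised carbon that leaks to SN1. The catechol needs two orthogonally protected oxygens. The chosen plan breaks no bond at either stereocentre after they are formed and needs no catechol protection.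

**Alternative 3:** Cutting the two C–H bonds at C2 and C3 leads to the achiral benzodioxine ester A6 and an asymmetric hydrogenation. Syn addition of H2 would give the cis ester A7, the wrong relative configuration. Epimerising C2 through its enolate would invite E1cB opening of the C3–O4 bond and scramble C3. A tetrasubstituted, doubly oxygenated enol-ether alkene with an ester is also a very hard hydrogenation substrate, and the aryl bromide may not survive. The chosen plan obtains trans directly.

Key step: step 5

Remarks on the chemistry (assumptions):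
- Compounds 1, 5 and 11 are taken as purchasable.
- The (S,S) catalyst is assigned from the facial sense known for simple aryl ketones; if the sense on 6 were opposite, the mirror-image catalyst would be used.
- The descriptor at C2 changes from S (7) to R (8) only because CO2Et outranks C3 and CH2OH does not; no bond at C2 is touched.

## Route

Step 1
Reactants: 1 acetosyringone, 1-(4-hydroxy-3,5-dimethoxyphenyl)ethan-1-one
Product: 2 1-[3,5-dimethoxy-4-(methoxymethoxy)phenyl]ethan-1-one
Conditions: MOMCl, i-Pr2NEt, CH2Cl2, 0 °C → rt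
Reagents that add atoms: chloromethyl methyl ether (MOMCl), COCCl
Why: O-alkylation of the phenol with an α-chloro ether (Williamson type); the acetal masks a phenol whose anion would block the Claisen condensation and later open the benzylic C3–O bond through a quinone methide.

Step 2
Reactants: 2 1-[3,5-dimethoxy-4-(methoxymethoxy)phenyl]ethan-1-one
Product: 3 ethyl 3-[3,5-dimethoxy-4-(methoxymethoxy)phenyl]-3-oxopropanoate
Conditions: NaH, (EtO)2CO, THF, reflux; then dil. HCl
Reagents that add atoms: diethyl carbonate, CCOC(=O)OCC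
Why: Crossed Claisen condensation of the methyl ketone enolate with a non-enolisable carbonate, driven by deprotonation of the β-keto ester formed; the MOM ether is stable to base.

Step 3
Reactants: 3 ethyl 3-[3,5-dimethoxy-4-(methoxymethoxy)phenyl]-3-oxopropanoate
Product: 4 ethyl 2-chloro-3-[3,5-dimethoxy-4-(methoxymethoxy)phenyl]-3-oxopropanoate (racemic)
Conditions: NCS (1.0 equiv), Mg(ClO4)2 (cat.), EtOAc, rt
Reagents that add atoms: N-chlorosuccinimide, O=C1CCC(=O)N1Cl
Why: Electrophilic α-chlorination of the enol of a 1,3-dicarbonyl compound; neutral conditions spare the MOM acetal and one equivalent limits dichlorination.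

Step 4
Reactants: 4 ethyl 2-chloro-3-[3,5-dimethoxy-4-(methoxymethoxy)phenyl]-3-oxopropanoate; 5 4-bromo-2-iodophenol
Product: 6 ethyl 2-(4-bromo-2-iodophenoxy)-3-[3,5-dimethoxy-4-(methoxymethoxy)phenyl]-3-oxopropanoate (racemic)
Conditions: K2CO3, acetone, rt → 50 °C
Reagents that add atoms: none
Why: SN2 displacement of chloride at the doubly activated carbon by the phenoxide, the Williamson etherification used for β-O-4 model compounds; it forms O1–C2 and places O1 para to bromine, and the new stereocentre is racemic and labile by design.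

Step 5
Reactants: 6 ethyl 2-(4-bromo-2-iodophenoxy)-3-[3,5-dimethoxy-4-(methoxymethoxy)phenyl]-3-oxopropanoate (racemic)
Product: 7 ethyl (2S,3R)-2-(4-bromo-2-iodophenoxy)-3-hydroxy-3-[3,5-dimethoxy-4-(methoxymethoxy)phenyl]propanoate
Conditions: RuCl[(S,S)-TsDPEN](p-cymene) (1–2 mol %), HCO2H/Et3N (5:2), DMF, 30 °C
Reagents that add atoms: none
Why: Noyori–Ikariya asymmetric transfer hydrogenation with dynamic kinetic resolution; the closest precedent is the syn-selective reduction of α-alkoxy-β-keto esters. The C2 methine of 6 lies between the aryl ketone and the ester and bears the aryloxy oxygen, so the Et3N/HCO2H medium should enolise it continuously and interconvert the two enantiomers faster than either is reduced. Hydride and proton pass from Ru–H and N–H to the C=O in a six-membered outer-sphere transition state; the catalyst should fix the C3 carbinol as R through the edge-to-face contact of its η6-arene with the syringyl ring, as with simple aryl ketones. C2 is set by the substrate: the enantiomer that places the C2–OAr bond anti to the incoming hydride (polar Felkin–Anh), with the ester beside the carbonyl oxygen, should be reduced faster, and this gives the syn (2S,3R) isomer. No ring is closed in this step; the closure in step 8 forms O4–C4a and carries both centres over unchanged, so syn in 7 becomes trans in 10. The step needs enantioface selectivity, syn selectivity and racemisation faster than reduction; these rest on the aryl ketone, the α-oxygen and the 1,3-dicarbonyl acidity of C2–H respectively. The iodide, the bromide, the MOM ether and the electron-rich ring should be inert to the ruthenium hydride.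

Step 6
Reactants: 7 ethyl (2S,3R)-2-(4-bromo-2-iodophenoxy)-3-hydroxy-3-[3,5-dimethoxy-4-(methoxymethoxy)phenyl]propanoate
Product: 8 (1R,2R)-2-(4-bromo-2-iodophenoxy)-1-[3,5-dimethoxy-4-(methoxymethoxy)phenyl]propane-1,3-diol
Conditions: LiBH4, THF, 0 °C → rt; aq. NH4Cl
Reagents that add atoms: none
Why: Hydride reduction of an ester activated by its α-aryloxy and β-hydroxy groups; aryl halides and the acetal are inert, and once the carbonyl is gone C2 can no longer epimerise.

Step 7
Reactants: 8 (1R,2R)-2-(4-bromo-2-iodophenoxy)-1-[3,5-dimethoxy-4-(methoxymethoxy)phenyl]propane-1,3-diol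
Product: 9 (1R,2R)-2-(4-bromo-2-iodophenoxy)-3-[(tert-butyldimethylsilyl)oxy]-1-[3,5-dimethoxy-4-(methoxymethoxy)phenyl]propan-1-ol
Conditions: TBSCl (1.05 equiv), imidazole, CH2Cl2, 0 °C
Reagents that add atoms: tert-butyldimethylsilyl chloride, CC(C)(C)[Si](C)(C)Cl
Why: Selective silylation of the primary hydroxyl over the hindered secondary benzylic one; it removes the competing seven-membered ring closure in step 8.

Step 8
Reactants: 9 (1R,2R)-2-(4-bromo-2-iodophenoxy)-3-[(tert-butyldimethylsilyl)oxy]-1-[3,5-dimethoxy-4-(methoxymethoxy)phenyl]propan-1-ol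
Product: 10 {[(2R,3R)-6-bromo-3-[3,5-dimethoxy-4-(methoxymethoxy)phenyl]-2,3-dihydro-1,4-benzodioxin-2-yl]methoxy}(tert-butyl)dimethylsilane
Conditions: CuI (10 mol %), 3,4,7,8-tetramethyl-1,10-phenanthroline (20 mol %), Cs2CO3, toluene, 100 °C
Reagents that add atoms: none
Why: Ullmann-type copper-catalysed intramolecular O-arylation of a secondary alkoxide; C–I should react well before C–Br, and the six-membered closure forms O4–C4a, so no bond at C2 or C3 is broken and (1R,2R)-syn becomes (2R,3R)-trans. Copper also avoids the β-hydride elimination open to a palladium alkoxide of a benzylic alcohol.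

Step 9
Reactants: 11 3,5-dihydroxybenzaldehyde
Product: 12 3,5-bis(methoxymethoxy)benzaldehyde
Conditions: MOMCl (2.5 equiv), i-Pr2NEt, CH2Cl2, 0 °C → rt
Reagents that add atoms: chloromethyl methyl ether (MOMCl), COCCl
Why: Double O-alkylation of the phenols; the same acetal as on the syringyl ring allows one final deprotection.

Step 10
Reactants: 12 3,5-bis(methoxymethoxy)benzaldehyde
Product: 13 1-ethenyl-3,5-bis(methoxymethoxy)benzene
Conditions: Ph3PCH3Br, KOt-Bu, THF, 0 °C → rt
Reagents that add atoms: methyltriphenylphosphonium bromide, C[P+](c1ccccc1)(c1ccccc1)c1ccccc1.[Br-]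
Why: Wittig methylenation of an aromatic aldehyde with the non-stabilised ylide; the acetals are stable to base.

Step 11
Reactants: 10 {[(2R,3R)-6-bromo-3-[3,5-dimethoxy-4-(methoxymethoxy)phenyl]-2,3-dihydro-1,4-benzodioxin-2-yl]methoxy}(tert-butyl)dimethylsilane; 13 1-ethenyl-3,5-bis(methoxymethoxy)benzene
Product: 14 {[(2R,3R)-6-[(E)-2-[3,5-bis(methoxymethoxy)phenyl]ethenyl]-3-[3,5-dimethoxy-4-(methoxymethoxy)phenyl]-2,3-dihydro-1,4-benzodioxin-2-yl]methoxy}(tert-butyl)dimethylsilane
Conditions: Pd2(dba)3 (2.5 mol %), [t-Bu3PH]BF4 (10 mol %), Cy2NMe, 1,4-dioxane, 90 °C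
Reagents that add atoms: none
Why: Mizoroki–Heck arylation of a styrene; the bulky electron-rich phosphine is chosen for the electron-rich aryl bromide, and syn insertion followed by syn β-hydride elimination should give the E-stilbene. Neither stereocentre is involved.

Step 12
Reactants: 14 {[(2R,3R)-6-[(E)-2-[3,5-bis(methoxymethoxy)phenyl]ethenyl]-3-[3,5-dimethoxy-4-(methoxymethoxy)phenyl]-2,3-dihydro-1,4-benzodioxin-2-yl]methoxy}(tert-butyl)dimethylsilane
Product: 15 5-[(E)-2-[(2R,3R)-3-(4-hydroxy-3,5-dimethoxyphenyl)-2-(hydroxymethyl)-2,3-dihydro-1,4-benzodioxin-6-yl]ethenyl]benzene-1,3-diol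
Conditions: HCl (1.25 M in MeOH), MeOH/THF, 0 → 40 °C
Reagents that add atoms: none
Why: Acid-catalysed acetal exchange should remove the three MOM groups and methanolysis the primary silyl ether; the trans ring is the thermodynamic one, so a reversible ionisation at C3 should return to 15 while C2 stays fixed.

## Compound list

1 | acetosyringone, 1-(4-hydroxy-3,5-dimethoxyphenyl)ethan-1-one | CC(=O)c1cc(OC)c(O)c(OC)c1 | starting material
2 | 1-[3,5-dimethoxy-4-(methoxymethoxy)phenyl]ethan-1-one | CC(=O)c1cc(OC)c(OCOC)c(OC)c1 | intermediate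
3 | ethyl 3-[3,5-dimethoxy-4-(methoxymethoxy)phenyl]-3-oxopropanoate | CCOC(=O)CC(=O)c1cc(OC)c(OCOC)c(OC)c1 | intermediate
4 | ethyl 2-chloro-3-[3,5-dimethoxy-4-(methoxymethoxy)phenyl]-3-oxopropanoate (racemic) | CCOC(=O)C(Cl)C(=O)c1cc(OC)c(OCOC)c(OC)c1 | intermediate
5 | 4-bromo-2-iodophenol | Oc1ccc(Br)cc1I | starting material
6 | ethyl 2-(4-bromo-2-iodophenoxy)-3-[3,5-dimethoxy-4-(methoxymethoxy)phenyl]-3-oxopropanoate (racemic) | CCOC(=O)C(Oc1ccc(Br)cc1I)C(=O)c1cc(OC)c(OCOC)c(OC)c1 | intermediate
7 | ethyl (2S,3R)-2-(4-bromo-2-iodophenoxy)-3-hydroxy-3-[3,5-dimethoxy-4-(methoxymethoxy)phenyl]propanoate | CCOC(=O)[C@@H](Oc1ccc(Br)cc1I)[C@H](O)c1cc(OC)c(OCOC)c(OC)c1 | intermediate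
8 | (1R,2R)-2-(4-bromo-2-iodophenoxy)-1-[3,5-dimethoxy-4-(methoxymethoxy)phenyl]propane-1,3-diol | OC[C@@H](Oc1ccc(Br)cc1I)[C@H](O)c1cc(OC)c(OCOC)c(OC)c1 | intermediate
9 | (1R,2R)-2-(4-bromo-2-iodophenoxy)-3-[(tert-butyldimethylsilyl)oxy]-1-[3,5-dimethoxy-4-(methoxymethoxy)phenyl]propan-1-ol | CC(C)(C)[Si](C)(C)OC[C@@H](Oc1ccc(Br)cc1I)[C@H](O)c1cc(OC)c(OCOC)c(OC)c1 | intermediate
10 | {[(2R,3R)-6-bromo-3-[3,5-dimethoxy-4-(methoxymethoxy)phenyl]-2,3-dihydro-1,4-benzodioxin-2-yl]methoxy}(tert-butyl)dimethylsilane | COCOc1c(OC)cc([C@H]2Oc3cc(Br)ccc3O[C@@H]2CO[Si](C)(C)C(C)(C)C)cc1OC | intermediate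
11 | 3,5-dihydroxybenzaldehyde | O=Cc1cc(O)cc(O)c1 | starting material
12 | 3,5-bis(methoxymethoxy)benzaldehyde | O=Cc1cc(OCOC)cc(OCOC)c1 | intermediate
13 | 1-ethenyl-3,5-bis(methoxymethoxy)benzene | C=Cc1cc(OCOC)cc(OCOC)c1 | intermediate
14 | {[(2R,3R)-6-[(E)-2-[3,5-bis(methoxymethoxy)phenyl]ethenyl]-3-[3,5-dimethoxy-4-(methoxymethoxy)phenyl]-2,3-dihydro-1,4-benzodioxin-2-yl]methoxy}(tert-butyl)dimethylsilane | COCOc1c(OC)cc([C@H]2Oc3cc(/C=C/c4cc(OCOC)cc(OCOC)c4)ccc3O[C@@H]2CO[Si](C)(C)C(C)(C)C)cc1OC | intermediate
15 | 5-[(E)-2-[(2R,3R)-3-(4-hydroxy-3,5-dimethoxyphenyl)-2-(hydroxymethyl)-2,3-dihydro-1,4-benzodioxin-6-yl]ethenyl]benzene-1,3-diol | COc1cc([C@H]2Oc3cc(/C=C/c4cc(O)cc(O)c4)ccc3O[C@@H]2CO)cc(OC)c1O | target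

## Step count and least certain steps

Total: 12 steps. Longest linear sequence: 10 steps (steps 1–8, 11, 12).

**Step 5 (key step).** The aryloxy group is bulkier and less basic than the alkoxy groups of the closest precedents. The syn preference could therefore be incomplete, or reduction could run ahead of racemisation for part of the material, lowering diastereo- and enantiopurity. The fallback uses an auxiliary and runs from 5 to 8. O-alkylation of 5 with purchased (S)-4-benzyl-3-(chloroacetyl)-1,3-oxazolidin-2-one (K2CO3, NaI, acetone) would give (S)-4-benzyl-3-[2-(4-bromo-2-iodophenoxy)acetyl]-1,3-oxazolidin-2-one F1. Its Z-boron enolate (Bu2BOTf, i-Pr2NEt, CH2Cl2, −78 °C) should add to 3,5-dimethoxy-4-(methoxymethoxy)benzaldehyde F2, made from syringaldehyde and MOMCl, in an Evans syn glycolate aldol reaction. This should give (S)-4-benzyl-3-[(2S,3R)-2-(4-bromo-2-iodophenoxy)-3-hydroxy-3-[3,5-dimethoxy-4-(methoxymethoxy)phenyl]propanoyl]-1,3-oxazolidin-2-one F3. LiBH4 would then cleave the auxiliary reductively and give 8.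

**Step 8.** The hindered benzylic alkoxide may couple slowly. Meanwhile base and heat could expel the aryloxide from C2 through epoxide formation, move the silyl group to the secondary oxygen, or remove iodine reductively. The fallback closes the ring at the benzylic bond under thermodynamic control and runs from 9 to 15. Deprotonation and iodine–magnesium exchange (i-PrMgCl·LiCl, 2.2 equiv, THF, −40 °C; selective for C–I over C–Br), then B(OMe)3 and H2O2/NaOH, would give (1R,2R)-2-(4-bromo-2-hydroxyphenoxy)-3-[(tert-butyldimethylsilyl)oxy]-1-[3,5-dimethoxy-4-(methoxymethoxy)phenyl]propan-1-ol F4. Aqueous HCl in THF should remove the acetal and the silyl group and ionise the p-hydroxybenzylic alcohol to its quinone methide. The new phenol traps it reversibly, and this should converge on the trans ring of [(2R,3R)-6-bromo-3-(4-hydroxy-3,5-dimethoxyphenyl)-2,3-dihydro-1,4-benzodioxin-2-yl]methanol F5 with C2 untouched. Heck coupling of F5 with 13 under the step 11 conditions would give the 5-O,3-O-bis(methoxymethyl) derivative of the target, F6, and the step 12 conditions would give 15.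

**Step 11.** Oxidative addition into the electron-rich bromide may be slow. Insertion with the opposite regiochemistry would give a 1,1-diarylethene, and palladium hydride could shift or isomerise the alkene. The fallback joins a preformed E-alkenyl boronate and runs from 13 (with 10) to 14. Cross-metathesis of 13 with vinylboronic acid pinacol ester (Grubbs second-generation catalyst, CH2Cl2, 40 °C) should give (E)-2-{2-[3,5-bis(methoxymethoxy)phenyl]ethenyl}-4,4,5,5-tetramethyl-1,3,2-dioxaborolane F7. Suzuki–Miyaura coupling with 10 (Pd(dppf)Cl2, K2CO3, dioxane/H2O, 80 °C) proceeds with retention of alkene geometry and would give 14.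

**Step 12.** Acid may ionise the C3–O4 bond with capture by methanol. The methoxymethyl cations set free may alkylate the electron-rich resorcinol ring, and the stilbene may oligomerise. The fallback moves the acid step ahead of the stilbene and ends with fluoride; it runs from 10 to 15. Treatment of 10 with methanolic HCl would give the bromo phenol F5 described above. Silylation of 11 (TBSCl, imidazole, DMF) would give 3,5-bis[(tert-butyldimethylsilyl)oxy]benzaldehyde F8, and methylenation as in step 10 would give 1-ethenyl-3,5-bis[(tert-butyldimethylsilyl)oxy]benzene F9. Heck coupling of F5 with F9 under the step 11 conditions would give the 3,5-bis(tert-butyldimethylsilyl) ether of the target, F10. TBAF buffered with AcOH in THF at 0 °C would give 15 without acid meeting the stilbene.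

**Step 4.** The base may simply turn 4 into its unreactive enolate. The phenoxide may attack chlorine instead of carbon (reductive dechlorination), or cleave the keto ester by retro-Claisen attack at the ketone. The fallback replaces the SN2 reaction by a carbenoid O–H insertion and runs from 3 to 6. Diazo transfer to 3 (p-acetamidobenzenesulfonyl azide, Et3N, MeCN) would give ethyl 2-diazo-3-[3,5-dimethoxy-4-(methoxymethoxy)phenyl]-3-oxopropanoate F11. Rh2(OAc)4-catalysed O–H insertion into 5 (CH2Cl2, 40 °C) would give 6.

## Further compounds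

F1 | step 5 | (S)-4-benzyl-3-[2-(4-bromo-2-iodophenoxy)acetyl]-1,3-oxazolidin-2-one | O=C1OC[C@H](Cc2ccccc2)N1C(=O)COc1ccc(Br)cc1I
F2 | step 5 | 3,5-dimethoxy-4-(methoxymethoxy)benzaldehyde | COCOc1c(OC)cc(C=O)cc1OC
F3 | step 5 | (S)-4-benzyl-3-[(2S,3R)-2-(4-bromo-2-iodophenoxy)-3-hydroxy-3-[3,5-dimethoxy-4-(methoxymethoxy)phenyl]propanoyl]-1,3-oxazolidin-2-one | O=C1OC[C@H](Cc2ccccc2)N1C(=O)[C@@H](Oc1ccc(Br)cc1I)[C@H](O)c1cc(OC)c(OCOC)c(OC)c1
F4 | step 8 | (1R,2R)-2-(4-bromo-2-hydroxyphenoxy)-3-[(tert-butyldimethylsilyl)oxy]-1-[3,5-dimethoxy-4-(methoxymethoxy)phenyl]propan-1-ol | CC(C)(C)[Si](C)(C)OC[C@@H](Oc1ccc(Br)cc1O)[C@H](O)c1cc(OC)c(OCOC)c(OC)c1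
F5 | step 8 | [(2R,3R)-6-bromo-3-(4-hydroxy-3,5-dimethoxyphenyl)-2,3-dihydro-1,4-benzodioxin-2-yl]methanol | COc1cc([C@H]2Oc3cc(Br)ccc3O[C@@H]2CO)cc(OC)c1O
F6 | step 8 | 4-[(2R,3R)-6-[(E)-2-[3,5-bis(methoxymethoxy)phenyl]ethenyl]-2-(hydroxymethyl)-2,3-dihydro-1,4-benzodioxin-3-yl]-2,6-dimethoxyphenol | COc1cc([C@H]2Oc3cc(/C=C/c4cc(OCOC)cc(OCOC)c4)ccc3O[C@@H]2CO)cc(OC)c1O
F7 | step 11 | (E)-2-{2-[3,5-bis(methoxymethoxy)phenyl]ethenyl}-4,4,5,5-tetramethyl-1,3,2-dioxaborolane | COCOc1cc(/C=C/B2OC(C)(C)C(C)(C)O2)cc(OCOC)c1
F8 | step 12 | 3,5-bis[(tert-butyldimethylsilyl)oxy]benzaldehyde | O=Cc1cc(O[Si](C)(C)C(C)(C)C)cc(O[Si](C)(C)C(C)(C)C)c1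
F9 | step 12 | 1-ethenyl-3,5-bis[(tert-butyldimethylsilyl)oxy]benzene | C=Cc1cc(O[Si](C)(C)C(C)(C)C)cc(O[Si](C)(C)C(C)(C)C)c1
F10 | step 12 | 4-[(2R,3R)-6-[(E)-2-{3,5-bis[(tert-butyldimethylsilyl)oxy]phenyl}ethenyl]-2-(hydroxymethyl)-2,3-dihydro-1,4-benzodioxin-3-yl]-2,6-dimethoxyphenol | COc1cc([C@H]2Oc3cc(/C=C/c4cc(O[Si](C)(C)C(C)(C)C)cc(O[Si](C)(C)C(C)(C)C)c4)ccc3O[C@@H]2CO)cc(OC)c1O
F11 | step 4 | ethyl 2-diazo-3-[3,5-dimethoxy-4-(methoxymethoxy)phenyl]-3-oxopropanoate | CCOC(=O)C(=[N+]=[N-])C(=O)c1cc(OC)c(OCOC)c(OC)c1
A1 | alternative 1 | piceatannol, 4-[(E)-2-(3,5-dihydroxyphenyl)ethenyl]benzene-1,2-diol | Oc1cc(O)cc(/C=C/c2ccc(O)c(O)c2)c1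
A2 | alternative 1 | sinapyl alcohol, 4-[(E)-3-hydroxyprop-1-enyl]-2,6-dimethoxyphenol | COc1cc(/C=C/CO)cc(OC)c1O
A3 | alternative 1 | 4-{2-[4-[(E)-2-(3,5-dihydroxyphenyl)ethenyl]-2-hydroxyphenoxy]-3-hydroxypropylidene}-2,6-dimethoxycyclohexa-2,5-dien-1-one (quinone methide, racemic) | COC1=CC(=CC(CO)Oc2ccc(/C=C/c3cc(O)cc(O)c3)cc2O)C=C(OC)C1=O
A4 | alternative 2 | ethyl (E)-3-[3,5-dimethoxy-4-(methoxymethoxy)phenyl]prop-2-enoate | CCOC(=O)/C=C/c1cc(OC)c(OCOC)c(OC)c1
A5 | alternative 2 | ethyl (2R,3S)-2,3-dihydroxy-3-[3,5-dimethoxy-4-(methoxymethoxy)phenyl]propanoate | CCOC(=O)[C@H](O)[C@@H](O)c1cc(OC)c(OCOC)c(OC)c1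
A6 | alternative 3 | ethyl 6-bromo-3-[3,5-dimethoxy-4-(methoxymethoxy)phenyl]-1,4-benzodioxine-2-carboxylate | CCOC(=O)C1=C(c2cc(OC)c(OCOC)c(OC)c2)Oc2cc(Br)ccc2O1
A7 | alternative 3 | ethyl (2R,3R)-6-bromo-3-[3,5-dimethoxy-4-(methoxymethoxy)phenyl]-2,3-dihydro-1,4-benzodioxine-2-carboxylate (cis) | COCOc1c(OC)cc([C@H]2Oc3cc(Br)ccc3O[C@H]2C(=O)OCC)cc1OC
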